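**Plan**
- Retrosynthesis cuts ring A at C7–C8 and C4a–C5 in one operation, then the C3–C1′ biaryl bond; ring C with its methyl carbon is bought as kojic acid.
- Enabling feature: C5(OH)–C6(OMe)–C7(OH) of ring A is a methoxymalonyl unit at the diacyl oxidation level, and C8–C8a–C4a is the CH3–C=CH edge of a 2-methyl-4-pyranone (ring C), so ring A is a [3+3] sum of the two.
- Forward: kojic acid → allomaltol → enol triflate, then Suzuki coupling joins ring B to ring C; separately, dimethyl methoxymalonate → diacid → dichloride.
- Ring A arises last, in one flask, by double C-acylation of the silyl dienol ether of the arylmethylpyranone; acidic work-up gives the target with no protecting groups.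
- Stereochemistry: the target has no stereocentre and no stereogenic double bond, so nothing has to be set.

Key step: step 7

Remark: the target is achiral, so "single enantiomer" places no demand on the route. The only stereogenic carbon on the way (the methoxy-bearing carbon of 12, racemic and labile) becomes an sp2 ring carbon.

**Step 1**
Reactants: 1 kojic acid [5-hydroxy-2-(hydroxymethyl)-4H-pyran-4-one]
Product: 2 chlorokojic acid [2-(chloromethyl)-5-hydroxy-4H-pyran-4-one]
Conditions: SOCl2 (neat), rt
Reagents that add atoms: thionyl chloride, O=S(Cl)Cl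
Why: Chlorodehydroxylation of the primary alcohol through its chlorosulfite is the standard first transformation of kojic acid and leaves the enolic 5-OH untouched.

**Step 2**
Reactants: 2 chlorokojic acid
Product: 3 allomaltol [5-hydroxy-2-methyl-4H-pyran-4-one]
Conditions: Zn dust, conc. HCl, H2O, 70 °C
Reagents that add atoms: none
Why: Dissolving-metal reductive dechlorination of the activated chloromethyl group by zinc in aqueous acid is the classical preparation of allomaltol.

**Step 3**
Reactants: 3 allomaltol
Product: 4 6-methyl-4-oxo-4H-pyran-3-yl trifluoromethanesulfonate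
Conditions: Tf2O, pyridine, CH2Cl2, –20 → 0 °C
Reagents that add atoms: trifluoromethanesulfonic anhydride, O=S(=O)(OS(=O)(=O)C(F)(F)F)C(F)(F)F
Why: O-Sulfonylation of the acidic enolic hydroxyl with triflic anhydride and pyridine should give the α-keto enol triflate, a known type of coupling partner from kojic-acid-derived pyranones.

**Step 4**
Reactants: 4 6-methyl-4-oxo-4H-pyran-3-yl trifluoromethanesulfonate; 5 (2,3,4-trimethoxyphenyl)boronic acid
Product: 6 2-methyl-5-(2,3,4-trimethoxyphenyl)-4H-pyran-4-one
Conditions: Pd(OAc)2 (5 mol %), SPhos (10 mol %), K3PO4, 1,4-dioxane–H2O (10:1), 80 °C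
Reagents that add atoms: none
Why: Suzuki–Miyaura coupling, in which the electron-poor enol triflate should add readily to Pd(0) and the biaryl phosphine should speed transmetalation and reductive elimination with the ortho-substituted, electron-rich boronic acid.

**Step 5**
Reactants: 7 dimethyl 2-methoxymalonate [dimethyl 2-methoxypropanedioate]
Product: 9 2-methoxymalonic acid [2-methoxypropanedioic acid], via dipotassium salt 8 (not isolated)
Conditions: KOH (2.2 equiv), MeOH–H2O, 0 °C → rt; then conc. HCl to pH 1 at 0 °C, continuous Et2O extraction, concentration below 30 °C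
Reagents that add atoms: potassium hydroxide, [K+].[OH-]
Why: Saponification of both methyl esters (BAc2) followed by cold acidification should give the malonic acid, which is kept cold to avoid decarboxylation.

**Step 6**
Reactants: 9 2-methoxymalonic acid
Product: 10 methoxymalonyl dichloride [2-methoxypropanedioyl dichloride]
Conditions: (COCl)2 (2.5 equiv), DMF (cat.), CH2Cl2, 0 °C → rt; concentration and short-path distillation under reduced pressure
Reagents that add atoms: oxalyl chloride, O=C(Cl)C(=O)Cl
Why: Vilsmeier-catalysed conversion of both carboxylic acids into acyl chlorides with oxalyl chloride is the usual route to substituted malonyl dichlorides and leaves only gaseous by-products.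

**Step 7**
Reactants: 6 2-methyl-5-(2,3,4-trimethoxyphenyl)-4H-pyran-4-one; 10 methoxymalonyl dichloride
Product: 14 5,7-dihydroxy-6-methoxy-3-(2,3,4-trimethoxyphenyl)-4H-chromen-4-one (target), via TBS dienol ether 11 (not isolated), via keto acyl chloride 12 (not isolated), via O5-TBS chromone 13 (not isolated)
Conditions: TBSOTf (1.1 equiv), iPr2NEt (1.2 equiv), CH2Cl2, 0 °C; then 10 (1.05 equiv), –78 °C, 0.02 M; then 2,6-lutidine (2.5 equiv), –78 °C → rt; then 1 M aq HCl, THF–MeOH, rt
Reagents that add atoms: tert-butyldimethylsilyl trifluoromethanesulfonate, CC(C)(C)[Si](C)(C)OS(=O)(=O)C(F)(F)F (its silyl group is present only in 11–13; none of its atoms remains in 14)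
Why: Proposed new method: O-silylation of 6 gives a 4-silyloxypyrylium triflate whose 2-methyl group is deprotonated by iPr2NEt to the dienol ether 11, a cyclic counterpart of a 1,3-bis(silyl enol ether) that is nucleophilic at the exocyclic carbon and at ring carbon C3; the exocyclic carbon attacks one acyl chloride of 10 (re-forming the pyrylium, then deprotonation to 12), 2,6-lutidine then removes HCl from the β-keto acyl chloride to give an acylketene that C3 captures, and proton loss, enolisation and an O4-to-O5 silyl shift give aromatic 13, from which acid removes silicon. The closest known reactions are C-acylation of pyrylium anhydrobases (2-methylenepyrans) and of bis(silyl enol ether) termini by acid chlorides, the formal [3+3] cyclocondensation of 1,3-bis(silyl enol ethers) with 1,3-dielectrophiles to phenols, and dienylketene benzannulation. The one ring closed is the six-membered carbocycle C4a–C5–C6–C7–C8–C8a, closed at C4a–C5 after the intermolecular C7–C8 bond, by 6π-electrocyclisation of the dienylketene or, equivalently, 6-(enolexo)-exo-trig C-acylation. No stereocentre is formed. The step needs C- rather than O-acylation at both sites: the TBS cap blocks O4, the aryl group blocks the other α-carbon of the pyranone, re-aromatisation to the pyrylium should direct the first attack to the exocyclic carbon, and either order of the two C-acylations closes the same ring. The central malonyl carbon must end para to C8a, so only the 6-methoxy isomer can form.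

**Compound list**
1 | kojic acid, 5-hydroxy-2-(hydroxymethyl)-4H-pyran-4-one | OCc1cc(=O)c(O)co1 | starting material
2 | chlorokojic acid, 2-(chloromethyl)-5-hydroxy-4H-pyran-4-one | ClCc1cc(=O)c(O)co1 | intermediate
3 | allomaltol, 5-hydroxy-2-methyl-4H-pyran-4-one | Cc1cc(=O)c(O)co1 | intermediate
4 | 6-methyl-4-oxo-4H-pyran-3-yl trifluoromethanesulfonate | Cc1cc(=O)c(OS(=O)(=O)C(F)(F)F)co1 | intermediate
5 | (2,3,4-trimethoxyphenyl)boronic acid | COc1ccc(B(O)O)c(OC)c1OC | starting material
6 | 2-methyl-5-(2,3,4-trimethoxyphenyl)-4H-pyran-4-one | COc1ccc(-c2coc(C)cc2=O)c(OC)c1OC | intermediate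
7 | dimethyl 2-methoxymalonate (dimethyl 2-methoxypropanedioate) | COC(C(=O)OC)C(=O)OC | starting material
8 | dipotassium 2-methoxypropanedioate (formed in the flask, not isolated) | COC(C(=O)[O-])C(=O)[O-].[K+].[K+] | intermediate
9 | 2-methoxymalonic acid (2-methoxypropanedioic acid) | COC(C(=O)O)C(=O)O | intermediate
10 | methoxymalonyl dichloride (2-methoxypropanedioyl dichloride) | COC(C(=O)Cl)C(=O)Cl | intermediate
11 | 4-{[tert-butyl(dimethyl)silyl]oxy}-2-methylidene-5-(2,3,4-trimethoxyphenyl)-2H-pyran (formed in the flask, not isolated) | C=C1C=C(O[Si](C)(C)C(C)(C)C)C(c2ccc(OC)c(OC)c2OC)=CO1 | intermediate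
12 | (4E)-4-[4-{[tert-butyl(dimethyl)silyl]oxy}-5-(2,3,4-trimethoxyphenyl)-2H-pyran-2-ylidene]-2-methoxy-3-oxobutanoyl chloride, racemic and labile at C2 (formed in the flask, not isolated) | COC(C(=O)Cl)C(=O)/C=C1\C=C(O[Si](C)(C)C(C)(C)C)C(c2ccc(OC)c(OC)c2OC)=CO1 | intermediate
13 | 5-{[tert-butyl(dimethyl)silyl]oxy}-7-hydroxy-6-methoxy-3-(2,3,4-trimethoxyphenyl)-4H-chromen-4-one (formed in the flask, not isolated) | COc1ccc(-c2coc3cc(O)c(OC)c(O[Si](C)(C)C(C)(C)C)c3c2=O)c(OC)c1OC | intermediate
14 | 5,7-dihydroxy-6-methoxy-3-(2,3,4-trimethoxyphenyl)-4H-chromen-4-one | COc1ccc(-c2coc3cc(O)c(OC)c(O)c3c2=O)c(OC)c1OC | target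

**Step count**
Total: 7 steps. Longest linear sequence: 5 steps (steps 1, 2, 3, 4 and 7, from kojic acid); the malonyl branch (steps 5 and 6) joins at step 7.

**Steps most likely to fail**

1. Step 7 (proposed new method). The second acylation may go intermolecularly and give oligomers, acylation may shift to oxygen after premature loss of silicon, or the acylketene may dimerise before C3 captures it. The fallback takes ring A from a preformed arene and builds the isoflavone by known chemistry; it sets out from boronic acid 5 and returns to the route at target 14.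
 - Commercial 1-[2,4-bis(benzyloxy)-6-hydroxyphenyl]ethan-1-one would undergo Elbs persulfate oxidation para to the free phenol (K2S2O8, aq NaOH) to potassium 3-acetyl-2,6-bis(benzyloxy)-4-hydroxyphenyl sulfate F1.
 - Aqueous HCl would hydrolyse this to 1-[2,4-bis(benzyloxy)-3,6-dihydroxyphenyl]ethan-1-one F2.
 - Methylation of the non-chelated hydroxyl (Me2SO4, K2CO3, acetone) should give 1-[2,4-bis(benzyloxy)-6-hydroxy-3-methoxyphenyl]ethan-1-one F3, in which the methoxy position is fixed relative to the phenol that becomes O1.
 - DMF dimethyl acetal would convert the acetyl group into (E)-1-[2,4-bis(benzyloxy)-6-hydroxy-3-methoxyphenyl]-3-(dimethylamino)prop-2-en-1-one F4.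
 - Iodine in methanol would cyclise this to 5,7-bis(benzyloxy)-3-iodo-6-methoxy-4H-chromen-4-one F5.
 - Suzuki coupling of this iodide with 5 [Pd(dppf)Cl2, K2CO3, dioxane–H2O] should give 5,7-bis(benzyloxy)-6-methoxy-3-(2,3,4-trimethoxyphenyl)-4H-chromen-4-one F6.
 - Hydrogenolysis (H2, Pd/C, EtOAc–MeOH) would then release 14.

2. Step 4. Base-mediated S–O cleavage of the triflate back to allomaltol, hydroxide addition to the pyranone, or protodeboronation of the electron-rich ortho-methoxy boronic acid may outrun transmetalation. The fallback forms the biaryl bond without base or water by Negishi coupling; it sets out from triflate 4 and returns at 6.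
 - Commercial 1-bromo-2,3,4-trimethoxybenzene would be lithiated (n-BuLi, THF, –78 °C) to (2,3,4-trimethoxyphenyl)lithium F7.
 - Transmetalation with ZnCl2 would give chlorido(2,3,4-trimethoxyphenyl)zinc F8.
 - Coupling of this organozinc with 4 [Pd2(dba)3, XPhos, THF, rt → 50 °C] should give 6.

3. Step 6. The HCl released may drive the half chloride to a ketene with decarboxylation or polymerisation, and material may be lost on distillation. The fallback activates the acid as its silyl ester under neutral conditions; it sets out from 9 and returns at 10.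
 - Hexamethyldisilazane would convert 9 into bis(trimethylsilyl) 2-methoxypropanedioate F9.
 - Oxalyl chloride with catalytic DMF in CH2Cl2 at 0 °C would convert this silyl ester into 10, with chlorotrimethylsilane in place of HCl.

**Further compounds**
F1 | step 7 | potassium 3-acetyl-2,6-bis(benzyloxy)-4-hydroxyphenyl sulfate | CC(=O)c1c(O)cc(OCc2ccccc2)c(OS(=O)(=O)[O-])c1OCc1ccccc1.[K+]
F2 | step 7 | 1-[2,4-bis(benzyloxy)-3,6-dihydroxyphenyl]ethan-1-one | CC(=O)c1c(O)cc(OCc2ccccc2)c(O)c1OCc1ccccc1
F3 | step 7 | 1-[2,4-bis(benzyloxy)-6-hydroxy-3-methoxyphenyl]ethan-1-one | CC(=O)c1c(O)cc(OCc2ccccc2)c(OC)c1OCc1ccccc1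
F4 | step 7 | (E)-1-[2,4-bis(benzyloxy)-6-hydroxy-3-methoxyphenyl]-3-(dimethylamino)prop-2-en-1-one | CN(C)/C=C/C(=O)c1c(O)cc(OCc2ccccc2)c(OC)c1OCc1ccccc1
F5 | step 7 | 5,7-bis(benzyloxy)-3-iodo-6-methoxy-4H-chromen-4-one | COc1c(OCc2ccccc2)cc2occ(I)c(=O)c2c1OCc1ccccc1
F6 | step 7 | 5,7-bis(benzyloxy)-6-methoxy-3-(2,3,4-trimethoxyphenyl)-4H-chromen-4-one | COc1ccc(-c2coc3cc(OCc4ccccc4)c(OC)c(OCc4ccccc4)c3c2=O)c(OC)c1OC
F7 | step 4 | (2,3,4-trimethoxyphenyl)lithium | [Li]c1ccc(OC)c(OC)c1OC
F8 | step 4 | chlorido(2,3,4-trimethoxyphenyl)zinc | Cl[Zn]c1ccc(OC)c(OC)c1OC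
F9 | step 6 | bis(trimethylsilyl) 2-methoxypropanedioate | COC(C(=O)O[Si](C)(C)C)C(=O)O[Si](C)(C)C
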